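## Analysis of the target

The target (9) is a flavanone: ring A is fused to the heterocyclic ring C (a chroman-4-one), and C2 carries the 4-hydroxyphenyl ring B. This is the naringenin skeleton, extended by a 3-methylbut-2-enyl (prenyl) group on C6 and an (E)-3,7-dimethylocta-2,6-dienyl (geranyl) group on C3'. The only stereocentre is C2 (S). It is benzylic, bonded to O1 and β to the C4 carbonyl, so base can open ring C by a retro-oxa-Michael reaction and reclose it without stereocontrol, and strong acid can ionise the C2–O1 bond. The E geometry of the first geranyl double bond is the only other stereochemical element. Three trisubstituted olefins are each placed where acid can cyclise them onto a neighbouring phenol to give a chroman. The three phenols differ in acidity: 7-OH is a vinylogous acid and the most acidic, 4'-OH is an ordinary phenol, and 5-OH is hydrogen-bonded to C4=O and the least reactive. The difficulty is regiochemical, not skeletal: ring A has two almost equivalent nucleophilic carbons, C6 and C8, and direct C-alkylation of the triphenol gives mixtures of O-, 6-, 8- and poly-alkylated products. The plan rests on the fact that each chain stands on a carbon next to a phenolic oxygen. C6 neighbours O5, whose other ortho carbon C4a is the ring fusion; C3' neighbours O4', whose two ortho carbons are equivalent. Each chain can therefore be attached to its oxygen first and then moved to the adjacent carbon.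

## Retrosynthetic reasoning

The last bond cut is O7–Si. Target 9 is traced back to its 7-O-triisopropylsilyl ether 8, because the 7-oxygen must be blocked throughout: it is the most acidic phenol and would otherwise be alkylated first, and a free 7-OH next to the C6 prenyl group would invite chroman formation under acid. A bulky silyl ether on a vinylogous-acid oxygen survives near-neutral alkylations and mild acid, and comes off with buffered fluoride, which touches neither C2 nor the olefins.

The central disconnection cuts the two C–C bonds that join the chains to the rings, C6–CH2 of the prenyl group and C3'–CH2 of the geranyl group. Each chain goes back to the neighbouring oxygen, which gives the bis-ether 6: 5-O-prenyl, 4'-O-geranyl, 7-O-silyl. Cutting here removes the C6/C8 question, since an allyl cation released from O5 has only C6 beside it, and one released from O4' has two equivalent ortho carbons. The forward reaction must ionise both ethers on an acidic clay and let each cation return through its CH2 end to the adjacent carbon. It must do so without cyclising the products and without touching C2. The ring A ether is expected to move first, passing through the mono-rearranged compound 7.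

The O5–CH2 bond of 6 is cut next, giving the 5-hydroxy compound 4 and prenol 5. The 5-OH is chelated and hindered, so the forward step has to alkylate a poor nucleophile without strong base, which would open ring C; a Mitsunobu etherification meets that need. It is placed last among the alkylations because the 5-O-prenyl ether is the most acid-labile group in the sequence.

The O4'–CH2 bond of 4 is then cut, giving the 7-O-silyl ether 2 and geraniol 3. With O7 blocked and O5 chelated, the 4'-OH is the only phenol that engages readily under Mitsunobu conditions, and SN2 displacement at the primary allylic carbon keeps the chain linear and E.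

Finally the O7–Si bond of 2 is cut to reach (2S)-naringenin 1. It supplies rings A, B and C and the C2 stereocentre, so no ring and no stereocentre has to be made. The forward silylation relies only on the acidity order 7-OH > 4'-OH > 5-OH.

## Alternatives that were turned down

Alternative 1: The disconnection is the aryl ether bond O1–C8a of ring C, with C4 at the alcohol oxidation level. The precursor is the chloro diol A2, (1S,3S)-1-[3-geranyl-4-(methoxymethoxy)phenyl]-3-[6-chloro-2,4-bis(methoxymethoxy)-3-(3-methylbut-2-enyl)phenyl]propane-1,3-diol. With Pd(OAc)2, a hindered di-tert-butylbiarylphosphine and Cs2CO3, palladium would insert into the C8a–Cl bond, the C2 alkoxide would replace chloride on the metal, and reductive elimination would close ring C. The product is the flavan-4-ol A1, (2S,4S)-3'-geranyl-5,7,4'-tris(methoxymethoxy)-6-prenylflavan-4-ol. Oxidation at C4 and removal of three methoxymethyl groups would follow.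
- For it: both chains are placed on simple arenes before the rings are joined, so the choices C6 versus C8 and ring A versus ring B never arise. On site control this plan is stronger than the chosen one, which must win C6 over C8 kinetically. The C2–O bond is not broken in the coupling, so a configuration set in the open chain is retained.
- Against it: the aryl chloride is electron-rich and ortho-substituted, a poor partner for oxidative addition. A secondary benzylic alkoxide on divalent palladium has β-hydrogens, so β-hydride elimination with hydrodechlorination competes with C–O bond formation. The C4 carbinol is a redox detour. The final removal of three acetal groups needs protic acid, the very conditions that close ortho-prenyl and ortho-geranyl phenols to chromans. Two arene fragments, their union, two carbinol centres, coupling, oxidation and deprotection add up to well over ten steps.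
- Comparison: the chosen route buys ring C and C2 ready-made, reaches the target in five steps, and exposes the olefins to acid only once, under controlled conditions.

Alternative 2: The disconnection is the aryl ketone bond C4–C4a, leading back to a 3-aryl-3-aryloxypropanoic acid whose aryloxy ring is mirror-symmetric. The precursor is acid A4, (3S)-3-[3,5-bis(tert-butyldimethylsilyloxy)-4-(3-methylbut-2-enyl)phenoxy]-3-[4-(tert-butyldimethylsilyloxy)-3-geranylphenyl]propanoic acid. Activated at low temperature as its mixed anhydride with trifluoroacetic acid, it would acylate the ring carbon ortho to the ether oxygen (intramolecular Friedel–Crafts acylation). The product is A3, the tris(tert-butyldimethylsilyl) ether of 9, which fluoride would unmask.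
- For it: the two carbons ortho to the ether oxygen of A4 are equivalent, so the C6/C8 problem is removed by symmetry and not by selectivity. On this point it is again stronger than the chosen plan. The ring is electron-rich enough for a mild activator, and the carbonyl arrives at the right oxidation level.
- Against it: C2 of A4 is a benzylic carbon with an aryloxy leaving group and a para-silyloxyphenyl donor, β to an activated acyl group. The trifluoroacetic acid set free can ionise the C2–O bond, or the anhydride can lose the phenol by β-elimination to a cinnamic acid; either path destroys the stereocentre. Making that hindered benzylic aryl ether requires a displacement at an electron-rich benzylic carbinol, which drifts towards SN1 behaviour and loss of optical purity. Three olefins and three aryl silyl ethers must survive an acidic acylating medium. Both arenes must be made with their chains first.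
- Comparison: the chosen route never makes or breaks a bond at C2 and builds no ring.

Alternative 3: The disconnection is the C4a–C5 bond of ring A, which is built last from a masked polyketide. The precursor is dioxinone A6, (2S)-2-[4-(tert-butyldimethylsilyloxy)-3-geranylphenyl]-6-{[2,2-dimethyl-5-(3-methylbut-2-enyl)-4-oxo-4H-1,3-dioxin-6-yl]methyl}-2,3-dihydro-4H-pyran-4-one. On heating it would lose acetone by a retro-[4+2] reaction. The acylketene carbon (future C5) would be attacked by the enol-ether α-carbon of the dihydropyranone (future C4a), and enolisation would aromatise ring A. The product is A5, the (2S)-4'-O-(tert-butyldimethylsilyl) derivative of the target.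
- For it: ring A is made with the prenyl group already on the carbon that becomes C6, so its position is fixed by construction. The 5,7-diol appears unprotected, and the ring closure is neutral, which suits the olefins. On regiocontrol and on protecting-group economy at ring A this is the better plan.
- Against it: A6 is a sensitive polycarbonyl compound whose enantioselective assembly is long, and ring B still needs its geranyl group. At the temperature of ketene generation the 2-aryl-dihydropyranone can open and lose the C2 configuration. The acylketene can also be captured by enol oxygen instead of carbon, or dimerise.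
- Comparison: against five steps from a natural flavanone, a de novo construction of ring A is a large investment in a ring that can be bought.

Key step: step 4

Assumption: (2S)-naringenin is bought as the single enantiomer; commercial material is often partly racemic, so it is checked by chiral HPLC and upgraded by crystallisation or chiral chromatography before use if needed.

## Route

Step 1
Reactants: 1 (2S)-naringenin
Product: 2 (2S)-7-O-(triisopropylsilyl)naringenin
Conditions: TIPSCl (1.05 equiv), imidazole (2 equiv), DMF, −10 → 0 °C
Reagents that add atoms: chlorotriisopropylsilane (TIPSCl), CC(C)[Si](Cl)(C(C)C)C(C)C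
Why: Silyl ether formation at the most acidic phenol: the 7-OH is a vinylogous carboxylic acid, the 4'-OH is markedly weaker and the 5-OH is tied up in a hydrogen bond to C4=O, so one equivalent of the bulky chloride at low temperature should stop at the 7-mono-ether. Imidazole is too weak a base to open ring C, so C2 is kept.

Step 2
Reactants: 2 (2S)-7-O-(triisopropylsilyl)naringenin; 3 geraniol
Product: 4 (2S)-4'-O-geranyl-7-O-(triisopropylsilyl)naringenin
Conditions: geraniol (1.1 equiv), PPh3, DIAD, THF, 0 °C → rt
Reagents that add atoms: none
Why: Mitsunobu etherification: of the two remaining phenols only the 4'-OH is acidic and accessible enough to protonate the betaine and attack the geranyloxyphosphonium ion, while the chelated 5-OH reacts far more slowly. SN2 displacement at the primary allylic carbon keeps the chain linear and E, and the near-neutral medium spares the silyl ether and C2.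

Step 3
Reactants: 4 (2S)-4'-O-geranyl-7-O-(triisopropylsilyl)naringenin; 5 3-methylbut-2-en-1-ol (prenol)
Product: 6 (2S)-4'-O-geranyl-5-O-(3-methylbut-2-enyl)-7-O-(triisopropylsilyl)naringenin
Conditions: prenol (2 equiv), PPh3 (2 equiv), DIAD (2 equiv), THF, 0 °C → rt; chromatography on Et3N-deactivated silica
Reagents that add atoms: none
Why: Mitsunobu etherification of a chelated ortho-acylphenol, a known way to alkylate the 5-hydroxyl of 7,4'-protected flavanones without strong base; with no other acidic OH left, excess reagent drives the slow reaction at this hindered phenol, again by SN2 at the primary allylic carbon. The acid-labile 5-O-prenyl ether is kept away from acidic silica.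

Step 4
Reactants: 6 (2S)-4'-O-geranyl-5-O-(3-methylbut-2-enyl)-7-O-(triisopropylsilyl)naringenin
Product: 8 (2S)-7-O-(triisopropylsilyl) derivative of the target, via 4'-O-geranyl-6-prenyl monoshift intermediate 7 (not isolated)
Conditions: montmorillonite K10 clay (idealised Al2Si4O10(OH)2, dried at 120 °C), CH2Cl2, −10 → 0 °C, short contact, then filtration
Reagents that add atoms: none
Why: Acid sites of the clay (Brønsted sites and exposed aluminium centres) bind each ether oxygen, at ring A as a chelate with the C4 carbonyl, and heterolyse the allylic O–CH2 bond to a contact ion pair of the phenol and a dimethylallyl or geranyl cation held at the surface. The cation collapses through its primary terminus onto the ring carbon next to the oxygen it left, and tautomerisation of the cyclohexadienone restores the phenol, so the net result is a [1,3] oxygen-to-carbon shift that forms C6–CH2 (prenyl) and C3'–CH2 (geranyl); the closest known reaction type is the clay-promoted dissociative [1,3] rearrangement of aryl prenyl and geranyl ethers, a Friedel–Crafts alkylation inside an ion pair and not a Claisen [3,3] shift, which would attach the tertiary carbon. No ring is closed and no stereocentre is made; C2 is a spectator, and the E geometry of the geranyl chain is kept because the allyl cation recombines faster than it rotates. The ring A ether, whose leaving group is a chelated vinylogous carboxylate, should ionise first (intermediate 7) and the ring B ether second. Selectivity for C6 over C8 comes from the substrate: C6 is the carbon adjacent to O5 in the ion pair, C4a is blocked, and C8 is reached only by a cation that has escaped the pair; at ring B the two ortho carbons are equivalent and the para carbon C1' is substituted. Attack through the tertiary end is disfavoured sterically, at C6 between two oxygen substituents, one of them carrying the bulky silyl group. Chroman formation is held back at ring A because the freed 5-OH is hydrogen-bonded to C4=O and O7 is silylated, and at ring B, where the 4'-OH is free, by dry clay, a non-coordinating solvent, low temperature and a short contact time ended by filtration.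

Step 5
Reactants: 8 (2S)-7-O-(triisopropylsilyl) derivative of the target
Product: 9 target
Conditions: Et3N·3HF, THF, 0 °C → rt
Reagents that add atoms: none
Why: Fluoride-mediated cleavage of an aryl silyl ether: the 7-O–Si bond, whose leaving group is a vinylogous carboxylate, should be cleaved readily by the mildly acidic, non-basic Et3N·3HF. This reagent does not open ring C, as a basic fluoride source could, and is not acidic enough to cyclise the prenyl and geranyl groups onto the phenols.

## Compound list

1 | (2S)-naringenin, (2S)-5,7-dihydroxy-2-(4-hydroxyphenyl)chroman-4-one | O=C1C[C@@H](c2ccc(O)cc2)Oc2cc(O)cc(O)c12 | starting material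
2 | (2S)-7-O-(triisopropylsilyl)naringenin, (2S)-5-hydroxy-2-(4-hydroxyphenyl)-7-(triisopropylsilyloxy)chroman-4-one | Oc1ccc([C@@H]2CC(=O)c3c(cc(O[Si](C(C)C)(C(C)C)C(C)C)cc3O)O2)cc1 | intermediate
3 | geraniol, (2E)-3,7-dimethylocta-2,6-dien-1-ol | CC(C)=CCC/C(C)=C/CO | starting material
4 | (2S)-4'-O-geranyl-7-O-(triisopropylsilyl)naringenin (geranyl ether at O4', free chelated 5-OH) | CC(C)=CCC/C(C)=C/COc1ccc([C@@H]2CC(=O)c3c(cc(O[Si](C(C)C)(C(C)C)C(C)C)cc3O)O2)cc1 | intermediate
5 | 3-methylbut-2-en-1-ol (prenol) | CC(C)=CCO | starting material
6 | (2S)-4'-O-geranyl-5-O-(3-methylbut-2-enyl)-7-O-(triisopropylsilyl)naringenin | CC(C)=CCC/C(C)=C/COc1ccc([C@@H]2CC(=O)c3c(cc(O[Si](C(C)C)(C(C)C)C(C)C)cc3OCC=C(C)C)O2)cc1 | intermediate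
7 | (2S)-4'-O-geranyl-6-(3-methylbut-2-enyl)-7-O-(triisopropylsilyl)naringenin (ring A rearranged, ring B still an ether; formed in the flask in step 4) | CC(C)=CCC/C(C)=C/COc1ccc([C@@H]2CC(=O)c3c(cc(O[Si](C(C)C)(C(C)C)C(C)C)c(CC=C(C)C)c3O)O2)cc1 | intermediate
8 | (2S)-7-O-(triisopropylsilyl) derivative of the target | CC(C)=CCC/C(C)=C/Cc1cc([C@@H]2CC(=O)c3c(cc(O[Si](C(C)C)(C(C)C)C(C)C)c(CC=C(C)C)c3O)O2)ccc1O | intermediate
9 | target | CC(C)=CCC/C(C)=C/Cc1cc([C@@H]2CC(=O)c3c(cc(O)c(CC=C(C)C)c3O)O2)ccc1O | target

## Step count and least certain steps

Total: 5 steps. Longest linear sequence: 5 steps from (2S)-naringenin 1. The optical purity at C2 should be checked by chiral HPLC on 2, 6 and 9.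

Step 4 (key step).
- What may go wrong: the allyl cations may escape their ion pairs, or the product phenols may be re-protonated. That leads to loss of the chains, to transfer to C8 or to another molecule, and to acid-catalysed cyclisation at ring B, where the new 3'-geranyl group sits beside a free 4'-OH. The ring B ether is expected to react more slowly, so ring A would sit on the acid while ring B is still reacting.
- Fallback (sets out from 4, returns at 9): the two transfers are done one at a time and the ring B phenol is capped in between. Clay treatment of 4, which has only one ionisable ether and can be stopped at partial conversion with recycling, should give (2S)-3'-geranyl-7-O-(triisopropylsilyl)naringenin F1. TIPSCl and imidazole in DMF then silylate the new 4'-OH to give (2S)-3'-geranyl-7,4'-bis-O-(triisopropylsilyl)naringenin F2. Mitsunobu reaction with prenol 5 gives (2S)-3'-geranyl-5-O-(3-methylbut-2-enyl)-7,4'-bis-O-(triisopropylsilyl)naringenin F3. A single clay shift on this 7,4'-bis-protected 5-O-prenyl flavanone, a substrate with no free phenol beside an olefin, gives the (2S)-7,4'-bis-O-(triisopropylsilyl) derivative of the target, F4. Et3N·3HF removes both silyl groups and gives 9.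

Step 3.
- What may go wrong: etherification of the hydrogen-bonded, hindered 5-OH may be slow, so the reagents are consumed in side reactions, and long exposure to the basic betaine may open ring C and erode the configuration at C2.
- Fallback (sets out from 4, returns at 6): alkylation under silver assistance instead of redox condensation. Treating 4 with 1-bromo-3-methylbut-2-ene and Ag2O in CH2Cl2 at room temperature in the dark (Purdie-type alkylation) lets halide abstraction drive O-alkylation of the weakly nucleophilic phenol under essentially neutral conditions. No new compound is involved.

Step 1.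
- What may go wrong: discrimination between the 7- and 4'-hydroxyls may be incomplete, because the imidazole-activated silyl chloride can also be attacked by the neutral, more nucleophilic 4'-phenol. Over-silylation and silylation at the wrong oxygen would cost material at the outset.
- Fallback (sets out from 1, returns at 9): O7 is blocked by alkylation instead of silylation. Mitsunobu reaction of 1 with one equivalent of allyl alcohol engages only the phenol acidic enough to protonate the betaine first and should give (2S)-7-O-allylnaringenin F5. The Mitsunobu reactions with 3 and then 5 give (2S)-7-O-allyl-4'-O-geranylnaringenin F6 and (2S)-7-O-allyl-4'-O-geranyl-5-O-(3-methylbut-2-enyl)naringenin F7. In the clay step the unsubstituted allyl ether cannot form a stabilised cation and should stay in place, giving the (2S)-7-O-allyl derivative of the target, F8. Catalytic Pd(PPh3)4 (zerovalent palladium) with morpholine in THF then removes the O-allyl group, the carbon-bound chains being inert, and gives 9.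

## Further compounds

F1 | step 4 | (2S)-3'-geranyl-7-O-(triisopropylsilyl)naringenin | CC(C)=CCC/C(C)=C/Cc1cc([C@@H]2CC(=O)c3c(cc(O[Si](C(C)C)(C(C)C)C(C)C)cc3O)O2)ccc1O
F2 | step 4 | (2S)-3'-geranyl-7,4'-bis-O-(triisopropylsilyl)naringenin | CC(C)=CCC/C(C)=C/Cc1cc([C@@H]2CC(=O)c3c(cc(O[Si](C(C)C)(C(C)C)C(C)C)cc3O)O2)ccc1O[Si](C(C)C)(C(C)C)C(C)C
F3 | step 4 | (2S)-3'-geranyl-5-O-(3-methylbut-2-enyl)-7,4'-bis-O-(triisopropylsilyl)naringenin | CC(C)=CCC/C(C)=C/Cc1cc([C@@H]2CC(=O)c3c(cc(O[Si](C(C)C)(C(C)C)C(C)C)cc3OCC=C(C)C)O2)ccc1O[Si](C(C)C)(C(C)C)C(C)C
F4 | step 4 | (2S)-7,4'-bis-O-(triisopropylsilyl) derivative of the target | CC(C)=CCC/C(C)=C/Cc1cc([C@@H]2CC(=O)c3c(cc(O[Si](C(C)C)(C(C)C)C(C)C)c(CC=C(C)C)c3O)O2)ccc1O[Si](C(C)C)(C(C)C)C(C)C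
F0 | step 3 | none | none
F5 | step 1 | (2S)-7-O-allylnaringenin | Oc1ccc([C@@H]2CC(=O)c3c(cc(OCC=C)cc3O)O2)cc1
F6 | step 1 | (2S)-7-O-allyl-4'-O-geranylnaringenin | CC(C)=CCC/C(C)=C/COc1ccc([C@@H]2CC(=O)c3c(cc(OCC=C)cc3O)O2)cc1
F7 | step 1 | (2S)-7-O-allyl-4'-O-geranyl-5-O-(3-methylbut-2-enyl)naringenin | CC(C)=CCC/C(C)=C/COc1ccc([C@@H]2CC(=O)c3c(cc(OCC=C)cc3OCC=C(C)C)O2)cc1
F8 | step 1 | (2S)-7-O-allyl derivative of the target | CC(C)=CCC/C(C)=C/Cc1cc([C@@H]2CC(=O)c3c(cc(OCC=C)c(CC=C(C)C)c3O)O2)ccc1O
A1 | alternative 1 | (2S,4S)-3'-geranyl-5,7,4'-tris(methoxymethoxy)-6-(3-methylbut-2-enyl)flavan-4-ol | CC(C)=CCC/C(C)=C/Cc1cc([C@@H]2C[C@H](O)c3c(cc(OCOC)c(CC=C(C)C)c3OCOC)O2)ccc1OCOC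
A2 | alternative 1 | (1S,3S)-1-[3-geranyl-4-(methoxymethoxy)phenyl]-3-[6-chloro-2,4-bis(methoxymethoxy)-3-(3-methylbut-2-enyl)phenyl]propane-1,3-diol | CC(C)=CCC/C(C)=C/Cc1cc([C@@H](O)C[C@H](O)c2c(Cl)cc(OCOC)c(CC=C(C)C)c2OCOC)ccc1OCOC
A3 | alternative 2 | (2S)-tris(tert-butyldimethylsilyl) ether of the target | CC(C)=CCC/C(C)=C/Cc1cc([C@@H]2CC(=O)c3c(cc(O[Si](C)(C)C(C)(C)C)c(CC=C(C)C)c3O[Si](C)(C)C(C)(C)C)O2)ccc1O[Si](C)(C)C(C)(C)C
A4 | alternative 2 | (3S)-3-[3,5-bis(tert-butyldimethylsilyloxy)-4-(3-methylbut-2-enyl)phenoxy]-3-[4-(tert-butyldimethylsilyloxy)-3-geranylphenyl]propanoic acid | CC(C)=CCC/C(C)=C/Cc1cc([C@H](CC(=O)O)Oc2cc(O[Si](C)(C)C(C)(C)C)c(CC=C(C)C)c(O[Si](C)(C)C(C)(C)C)c2)ccc1O[Si](C)(C)C(C)(C)C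
A5 | alternative 3 | (2S)-4'-O-(tert-butyldimethylsilyl) derivative of the target | CC(C)=CCC/C(C)=C/Cc1cc([C@@H]2CC(=O)c3c(cc(O)c(CC=C(C)C)c3O)O2)ccc1O[Si](C)(C)C(C)(C)C
A6 | alternative 3 | (2S)-2-[4-(tert-butyldimethylsilyloxy)-3-geranylphenyl]-6-{[2,2-dimethyl-5-(3-methylbut-2-enyl)-4-oxo-4H-1,3-dioxin-6-yl]methyl}-2,3-dihydro-4H-pyran-4-one | CC(C)=CCC/C(C)=C/Cc1cc([C@@H]2CC(=O)C=C(CC3=C(CC=C(C)C)C(=O)OC(C)(C)O3)O2)ccc1O[Si](C)(C)C(C)(C)C
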